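A run of 30 h is longer than the 9.50 h first half-life of fresh L in the west flask, so you should treat the catalyst there as a decaying drive, not a constant one.

common to all: Z 0.034 M; L 0.1 mol%; time 30 h
- north-east: temperature 85 °C
- south-west: at 85 °C until 6.0 h, from then on at 55 °C
- west: temperature 70 °C
- north-west: temperature 55 °C

* the best flask by amount of Q, in percent of the Z charged; "all alike" if 1.5 percentage points covers them all (north-east / south-west / west / north-west / all alike)
* amount of Q at the end, in percent of the Z charged, north-east
* amount of Q at the end, in percent of the Z charged, south-west
* amount of Q at the end, in percent of the Z charged, west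
* amount of Q at the end, in percent of the Z charged, north-west

- in percentages every species weighs as the Z in it: one Z.Q counts as two
- for a step with 2 of a species take k times the square, and two of it per event
- the list of constants is for 70 °C, to be carried to other temperatures by the activation energies and enthalpies
- in a conversion G counts as not yet reacted

    Z ⇌ G (K1 = 2.7, k1 = 9.0 × 10⁻⁵ s⁻¹, Ea1 = 121 kJ mol⁻¹, ΔH1 = 6.00 kJ mol⁻¹)
    Z + L → L + Q (k2 = 0.84 M⁻¹ s⁻¹, Ea2 = 39.0 kJ mol⁻¹)
    L + G → L + E (k3 = 1.0 M⁻¹ s⁻¹, Ea3 = 56.0 kJ mol⁻¹)
    2 L → L2 (k4 = 0.43 M⁻¹ s⁻¹, Ea4 = 49.0 kJ mol⁻¹)
    Z + Q → Z.Q (k5 = 7.9 × 10⁻⁵ M⁻¹ s⁻¹, Ea5 = 76.0 kJ mol⁻¹)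
    (constants at 70 °C)

- My reckoning is for the west flask and works with what is left. The routes to Q and E give L back, while pairing into L2 removes it.
- Z and G exchange with a time constant of 2.25 h, shorter than the half-life of L. You may therefore treat them as one pool held at the ratio 2.7, which is the usual pre-equilibrium.
- The pool drains in proportion to L, and L drains in proportion to itself times L. Divide one rate by the other and time drops out: at a constant temperature, the fraction of Z plus G left equals the fraction of L left raised to a fixed power.
- That power, the leftover exponent, is the pool-weighted constant of leaving divided by twice the constant of pairing: 1.11.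
- Which numbers must be good? The side step to Z.Q may stay rough in the west flask: even with Q at the whole charge, it runs at 9.40% of the rate of fresh L on Z.
- The equilibrium constant may stay rough too: at twice its value the exponent reads 1.13.
- The constant of Z going to G is absent from the exponent, but it has to keep the exchange quicker than the decay of L.
- The pairing constant and the charge of L do matter. With twice the pairing constant, the west flask keeps 33.1% of its pool at the end; with twice the L, it keeps 11.0%.
- Now the number itself. The fraction of L left is the reciprocal of one plus elapsed time over half-life, which gives 24.1% for the west flask at the end. Raised to the exponent, that leaves 20.5% of the charge as Z plus G, a conversion of 79.5%. My reckoning stops there: it does not split the turned part between Q and E.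
- The forecast gives Q as 20.5% north-east, 19.5% south-west, 31% west and 44% north-west, with north-west best. Its ground for the cold flask: “the catalyst takes Z to Q before much G builds up”.
- The simulation gives 20.7% north-east, 19.8% south-west, 30.5% west and 43.7% north-west, so north-west leads, as the forecast said.
- The west flask ends with 24.1% of its L and 20.6% of the charge as Z plus G, beside the reckoned 24.1% and 20.5%. A neighbour of the south-west flask, run with 0.025 mol% of L, keeps 62.0% of its L. The exponent is only borrowed here, since it was reckoned for 70 °C and this neighbour ran at 85 °C and then 55 °C; it turns that into 58.8%, and the neighbour's Z plus G stands at 58.5%. The west flask has not come to rest at 30.0 h: by 300 h its Z plus G is down to 1.65%, E has risen from 47.2% to 60.7%, and Q has risen from 30.5% to 33.5%.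

The constants used here are assumed; no experiment stands behind them.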